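**Retrosynthetic overview**

- The target is a single benzene ring (ring A) in which the phenol carbon C1 lies between the bromines on C2 and C6. In the deoxy arene this C1–H is the only ring hydrogen flanked by two bromines, hence the most acidic, and the whole plan rests on that.
- Disconnection 1 (last bond made on the ring): C1–O, formed by deprotonative magnesiation of silyl-protected 2,3,5-tribromobenzyl alcohol, borylation and peroxide oxidation in one pot.
- Disconnection 2: the O–Si bond and the benzylic C–H bond lead back to 2,3,5-tribromobenzaldehyde (silylation, hydride reduction).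
- Disconnection 3: the C3–Br bond beside the benzylic carbon leads back to the C–N bond of 2-amino-3,5-dibromobenzaldehyde (Sandmeyer reaction), which already carries the other two bromines in the right places.
- No ring is formed: ring A is bought in, and all three bromines are in place before the ring oxygen arrives, which avoids electrophilic halogenation of an electron-rich phenol.

Key step: step 4

Assumption: TMPMgCl·LiCl (TMP = 2,2,6,6-tetramethylpiperidin-1-yl) is taken as the commercial THF/toluene solution and treated as a reagent; the target has no stereocentre, so no stereocontrol is required.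

Step 1
Reactants: 1 2-amino-3,5-dibromobenzaldehyde
Product: 3 2,3,5-tribromobenzaldehyde, via diazonium bromide 2 (not isolated)
Conditions: NaNO2, 48% aq HBr, AcOH, 0–5 °C; then CuBr, 48% aq HBr, 0 → 70 °C
Reagents that add atoms: hydrobromic acid, Br
Why: Sandmeyer reaction: nitrosation of the weakly basic aniline in strong acid gives diazonium salt 2, which CuBr reduces by single-electron transfer to an aryl radical that takes bromine from the CuBr2 so formed, while the aldehyde is inert under these acidic conditions.

Step 2
Reactants: 3 2,3,5-tribromobenzaldehyde
Product: 4 (2,3,5-tribromophenyl)methanol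
Conditions: NaBH4, MeOH/THF, 0 °C
Reagents that add atoms: none
Why: Hydride reduction of an aldehyde with NaBH4, which is chemoselective for the carbonyl group and leaves the three aryl C–Br bonds untouched.

Step 3
Reactants: 4 (2,3,5-tribromophenyl)methanol; 5 chlorotriisopropylsilane
Product: 6 triisopropyl[(2,3,5-tribromobenzyl)oxy]silane
Conditions: imidazole, DMF, 0 °C → rt
Reagents that add atoms: chlorotriisopropylsilane (5), CC(C)[Si](Cl)(C(C)C)C(C)C
Why: Imidazole-promoted silyl ether formation: the unhindered primary benzylic alcohol attacks the silicon of the N-silylimidazolium formed from 5, giving a bulky, base-stable and weakly coordinating ether that should survive the amide base and the alkaline peroxide of step 4.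

Step 4
Reactants: 6 triisopropyl[(2,3,5-tribromobenzyl)oxy]silane; 7 trimethyl borate
Product: 10 2,3,6-tribromo-4-[(triisopropylsilyloxy)methyl]phenol, via arylmagnesium chloride 8 (not isolated), via dimethyl arylboronate 9 (not isolated)
Conditions: TMPMgCl·LiCl (1.3 equiv), THF, −20 → 0 °C; 7 (2 equiv), −20 °C → rt; 30% aq H2O2 then aq NaOH, 0 °C; Na2SO3, then dilute HCl to pH 4
Reagents that add atoms: hydrogen peroxide, OO
Why: The hindered amide base TMPMgCl·LiCl removes the ring proton at the carbon that becomes phenol C1, the only C–H flanked by two bromines (the third bromine sits meta to it), to give arylmagnesium 8; B(OMe)3 captures 8 as an ate complex that collapses to boronate 9, hydroperoxide adds to boron, the aryl group shifts from boron to oxygen with loss of hydroxide, and hydrolysis of the aryl borate releases phenol 10. The closest known reaction type is the deprotonative magnesiation of polyhaloarenes with TMP-magnesium amides followed by borylation and peroxide oxidation, a one-pot arene hydroxylation. No ring is closed and no stereocentre is formed. The selectivity needed is C1–H over C5–H; it is secured by acidity (two ortho bromines against one ortho bromine and an alkyl group) and by the bulky triisopropylsilyl ether, which shields C5–H and offers magnesium no useful coordination site, and because the same anion is also the thermodynamically preferred one, bromine migration has no driving force. The largely covalent C–Mg bond should neither exchange with the C–Br bonds nor expel magnesium halide to an aryne at or below 0 °C, and adding the peroxide before the base should let oxidation outrun protodeboronation of the di-ortho-bromo boronate.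

Step 5
Reactants: 10 2,3,6-tribromo-4-[(triisopropylsilyloxy)methyl]phenol
Product: 11 2,3,6-tribromo-4-(hydroxymethyl)phenol
Conditions: Bu4NF, AcOH, THF, 0 °C → rt; aq NaH2PO4 work-up
Reagents that add atoms: none
Why: Fluoride-mediated desilylation driven by the strong Si–F bond, with AcOH buffering the medium so that the acidic tribromophenol and the para-hydroxybenzylic alcohol are not exposed to strongly basic fluoride, and with no other group in 10 that responds to fluoride.

**Compound list**

1 | 2-amino-3,5-dibromobenzaldehyde | Nc1c(Br)cc(Br)cc1C=O | starting material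
2 | 2,4-dibromo-6-formylbenzenediazonium bromide (diazonium bromide) | O=Cc1cc(Br)cc(Br)c1[N+]#N.[Br-] | intermediate
3 | 2,3,5-tribromobenzaldehyde | O=Cc1cc(Br)cc(Br)c1Br | intermediate
4 | (2,3,5-tribromophenyl)methanol | OCc1cc(Br)cc(Br)c1Br | intermediate
5 | chlorotriisopropylsilane | CC(C)[Si](Cl)(C(C)C)C(C)C | starting material
6 | triisopropyl[(2,3,5-tribromobenzyl)oxy]silane | CC(C)[Si](OCc1cc(Br)cc(Br)c1Br)(C(C)C)C(C)C | intermediate
7 | trimethyl borate | COB(OC)OC | starting material
8 | [2,3,6-tribromo-4-(triisopropylsilyloxymethyl)phenyl]magnesium chloride (arylmagnesium chloride) | CC(C)[Si](OCc1cc(Br)c([Mg]Cl)c(Br)c1Br)(C(C)C)C(C)C | intermediate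
9 | dimethyl [2,3,6-tribromo-4-(triisopropylsilyloxymethyl)phenyl]boronate (dimethyl arylboronate) | CC(C)[Si](OCc1cc(Br)c(B(OC)OC)c(Br)c1Br)(C(C)C)C(C)C | intermediate
10 | 2,3,6-tribromo-4-[(triisopropylsilyloxy)methyl]phenol | CC(C)[Si](OCc1cc(Br)c(O)c(Br)c1Br)(C(C)C)C(C)C | intermediate
11 | 2,3,6-tribromo-4-(hydroxymethyl)phenol | OCc1cc(Br)c(O)c(Br)c1Br | target

Total step count: 5. Longest linear sequence: 5 steps (1 → 3 → 4 → 6 → 10 → 11).

**Steps most likely to fail**

1. Step 4. Deprotonation may be too slow at the temperatures where the ortho-bromo arylmagnesium is stable, so that warming brings loss of magnesium halide to an aryne or bromine migration; the di-ortho-bromo boronate may also protodeboronate in the alkaline medium before the aryl shift to oxygen. The fallback sets out from 6 and comes back to the route at 10. LiN(i-Pr)2 is added at −78 °C to a THF solution that already holds 6 and B(O-i-Pr)3, so that the transient aryllithium is intercepted as it forms and gives lithium aryl(triisopropoxy)borate F1. Exchange with pinacol and AcOH gives the isolable triisopropyl{[2,3,5-tribromo-4-(4,4,5,5-tetramethyl-1,3,2-dioxaborolan-2-yl)benzyl]oxy}silane F2. F2 is then oxidised under non-basic conditions with KHSO5 (as the triple salt 2KHSO5·KHSO4·K2SO4) in aqueous acetone at 0 °C to phenol 10.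

2. Step 1. Diazotisation of the weakly basic, doubly ortho-substituted aniline may stay incomplete in aqueous acid, and water may capture the diazonium ion (hydrolysis to a phenol) or it may be reduced (hydrodediazoniation) before bromine transfer. The fallback sets out from 1 and comes back at 3. Non-aqueous nitrosation with NOBF4 in MeCN at −30 → 0 °C and precipitation with Et2O should give the isolable 2,4-dibromo-6-formylbenzenediazonium tetrafluoroborate F3. Bromodediazoniation of F3 with Bu4NBr and catalytic CuBr/CuBr2 in dry MeCN at rt then gives 3.

3. Step 5. Fluoride attack on the hindered triisopropylsilyl group may be sluggish under the buffered conditions. Forcing it risks ionisation at the para-hydroxybenzylic position with oligomerisation, and loss of the acidic product as its tetrabutylammonium phenoxide on isolation. The fallback sets out from 4 and comes back at 11, replacing the fluoride-labile group by one that is removed by mild acid solvolysis. Alcohol 4 is silylated with tert-butylchlorodimethylsilane and imidazole in DMF to tert-butyl(dimethyl)[(2,3,5-tribromobenzyl)oxy]silane F4. The conditions of step 4 convert F4 through the arylmagnesium chloride F5 and the dimethyl arylboronate F6 into 2,3,6-tribromo-4-{[tert-butyl(dimethyl)silyl]oxymethyl}phenol F7. F7 is cleaved with AcOH/THF/H2O (3:1:1) at rt to 40 °C to give 11.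

**Further compounds**

F1 | step 4 | lithium triisopropoxy[2,3,6-tribromo-4-(triisopropylsilyloxymethyl)phenyl]borate | [Li+].CC(C)O[B-](OC(C)C)(OC(C)C)c1c(Br)cc(CO[Si](C(C)C)(C(C)C)C(C)C)c(Br)c1Br
F2 | step 4 | triisopropyl{[2,3,5-tribromo-4-(4,4,5,5-tetramethyl-1,3,2-dioxaborolan-2-yl)benzyl]oxy}silane | CC(C)[Si](OCc1cc(Br)c(B2OC(C)(C)C(C)(C)O2)c(Br)c1Br)(C(C)C)C(C)C
F3 | step 1 | 2,4-dibromo-6-formylbenzenediazonium tetrafluoroborate | O=Cc1cc(Br)cc(Br)c1[N+]#N.F[B-](F)(F)F
F4 | step 5 | tert-butyl(dimethyl)[(2,3,5-tribromobenzyl)oxy]silane | CC(C)(C)[Si](C)(C)OCc1cc(Br)cc(Br)c1Br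
F5 | step 5 | [2,3,6-tribromo-4-(tert-butyldimethylsilyloxymethyl)phenyl]magnesium chloride | CC(C)(C)[Si](C)(C)OCc1cc(Br)c([Mg]Cl)c(Br)c1Br
F6 | step 5 | dimethyl [2,3,6-tribromo-4-(tert-butyldimethylsilyloxymethyl)phenyl]boronate | CC(C)(C)[Si](C)(C)OCc1cc(Br)c(B(OC)OC)c(Br)c1Br
F7 | step 5 | 2,3,6-tribromo-4-{[tert-butyl(dimethyl)silyl]oxymethyl}phenol | CC(C)(C)[Si](C)(C)OCc1cc(Br)c(O)c(Br)c1Br
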